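The runs were generated by integration for substances that don't exist, and the scatter is random.

- Monday's flask stands at 30.0 h with less other capture product than target (24% against 50%), and Wednesday's flask with more (50% against 28%). So I must judge the new flask, with 5.00 equiv of second nucleophile, before charging it, and I keep that charge if target ends level or ahead.

all flasks: starting material 0.14 M
- Monday's: first nucleophile 3 equiv; second nucleophile 2.5 equiv; protic impurity 0.14 M; run made earlier
- Wednesday's: first nucleophile 3 equiv; second nucleophile 10 equiv; protic impurity 0.14 M; run made earlier
- flask: first nucleophile 3.00 equiv; second nucleophile 5.00 equiv; protic impurity 0.140 M; time 40 h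

- Monday's (time / h: other capture product / %, target / %): 8.00: 11, 21; 15.0: 10, 30; 25.0: 20, 43; 30.0: 24, 50
- Wednesday's (time / h: other capture product / %, target / %): 8.00: 15, 7; 15.0: 34, 12; 25.0: 44, 21; 30.0: 50, 28

(readings scatter by 2 percentage points)

- the analysis behind the earlier runs scatters by 2 percentage points, standard deviation

1. ratio of other capture product to target at 20 min
2. ratio of other capture product to target at 40 h

- I assume that each product forms in proportion to its nucleophile, and I freeze both nucleophiles at their charges, less what the protic impurity can take from the second nucleophile, one for one.
- Wednesday's flask at 30.0 h then gives the selectivity factor s, the ratio of the products divided by c(second nucleophile)/c(first nucleophile), with the impurity's share taken off the second nucleophile, as 0.595. This is a reading, and its weak point is the scatter of 2 percentage points on 28% of target.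
- For the new flask I take the full charge at 20 min, which gives 0.992. With the impurity's share removed, the ratio being formed is 0.794, and I expect the summed ratio at 40 h between these two.
- Both stand below one, so I charge 5.00 equiv.
- The forecast gives 1.2 and 0.95, holding that “The nucleophiles only set the partition between products.” Its early ratio is higher than mine, and its late one lies inside my range.

The new flask gives 1.05 at 20 min and 0.919 at 40 h, so both forecast values held. At 40.0 h the protic impurity stands at 0.338% of its charge and the second nucleophile at 72.3% of its own. With s, the late ratio falls inside my range, while the early one stands above 0.992.

    second nucleophile + protic impurity → quenched reagent (k = 0.260 M⁻¹ h⁻¹)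
    first nucleophile + intermediate → target (k = 410 M⁻¹ h⁻¹)
    starting material → intermediate (k = 0.0420 h⁻¹)
    second nucleophile + intermediate → other capture product (k = 260 M⁻¹ h⁻¹)

- For the neighbour flask with 1.80 equiv of first nucleophile, s gives 1.65 early and 1.32 for the ratio formed late. That neighbour flask gives 1.75 at 20 min and 1.54 at 40 h.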